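Everything hinges on disconnecting the C3–O and C4–O bonds to an E C3=C4 alkene governed from C1, the carbinol carbon on C4 of the 2,4-disubstituted oxazole ring. The feature used is that O1 and O3 are 1,3-syn and O3/O4 anti: an O1 tert-butyl carbonate is cyclised onto C3=C4 with IBr, creating in one operation the C3–O and C4–I bonds, a 1,3-dioxan-2-one ring and the C3 and C4 stereocentres. The precursor is the (1R,3E,5S)-homoallylic Boc carbonate bearing the bis-oxazole at C1 and a TBS ether at C5. The iodide is later exchanged for oxygen with net retention through the 3,4-epoxide, and opening the carbonate leaves O1 as the sole free hydroxyl for acylation.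

Key step: step 8

Remark: the side chain is numbered C1 (carbinol carbon on oxazole C4) to C6 (methyl), with O1, O3, O4, O5 on the corresponding carbons; Ar = 2-(1,3-oxazol-5-ylmethyl)-1,3-oxazol-4-yl; compounds 3, 10, 17 and the reagent (+)-Ipc2B(allyl) are assumed to be purchasable.

**Step 1**
Reactants: 1 1,3-oxazol-5-ylmethanol
Product: 2 5-(chloromethyl)-1,3-oxazole
Conditions: SOCl2, CH2Cl2, 0 °C → rt; aq. NaHCO3
Reagents that add atoms: thionyl chloride, O=S(Cl)Cl
Why: Deoxychlorination of a primary heterobenzylic alcohol through its chlorosulfite is routine, and the weakly basic oxazole is recovered as the free base after bicarbonate work-up.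

**Step 2**
Reactants: 2 5-(chloromethyl)-1,3-oxazole; 3 ethyl 2-chloro-1,3-oxazole-4-carboxylate
Product: 5 ethyl 2-(1,3-oxazol-5-ylmethyl)-1,3-oxazole-4-carboxylate, via oxazol-5-ylmethylzinc chloride 4 (not isolated)
Conditions: Zn dust, LiCl, THF, 25 °C; then 3, Pd(PPh3)4 (5 mol%), THF, 50 °C
Reagents that add atoms: none
Why: LiCl-assisted zinc insertion into the benzylic-type C–Cl bond gives a heterobenzylic zinc reagent, and its Negishi cross-coupling at the activated C2–Cl of the oxazole ester should form the CH2–C2 bond while the ester and the oxazole C–H bonds stay untouched.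

**Step 3**
Reactants: 5 ethyl 2-(1,3-oxazol-5-ylmethyl)-1,3-oxazole-4-carboxylate
Product: 7 2-(1,3-oxazol-5-ylmethyl)-1,3-oxazole-4-carbaldehyde, via aluminium hemiacetal 6 (not isolated)
Conditions: DIBAL-H, CH2Cl2, −78 °C; Rochelle salt
Reagents that add atoms: none
Why: DIBAL-H half-reduction of an ester works because the tetrahedral aluminium hemiacetal persists at −78 °C and releases the aldehyde only on work-up, a standard transformation of oxazole-4-carboxylates.

**Step 4**
Reactants: 7 2-(1,3-oxazol-5-ylmethyl)-1,3-oxazole-4-carbaldehyde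
Product: 9 (1R)-1-Ar-but-3-en-1-ol, via diisopinocampheylborinate ester 8 (not isolated)
Conditions: (+)-Ipc2B(allyl), Et2O, −78 °C; then NaOH, H2O2, 0 °C → rt
Reagents that add atoms: (+)-B-allyldiisopinocampheylborane, C=CCB([C@H]1C[C@H]2C[C@@H]([C@@H]1C)C2(C)C)[C@H]1C[C@H]2C[C@@H]([C@@H]1C)C2(C)C
Why: Brown asymmetric allylboration proceeds through a closed six-membered chair transition state in which the isopinocampheyl groups of the (−)-α-pinene-derived reagent direct allyl transfer to the Re face of the aldehyde, which should set C1 as R.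

**Step 5**
Reactants: 10 (S)-but-3-en-2-ol
Product: 11 (S)-(but-3-en-2-yloxy)(tert-butyl)dimethylsilane
Conditions: TBSCl, imidazole, CH2Cl2, rt
Reagents that add atoms: tert-butyldimethylsilyl chloride, CC(C)(C)[Si](C)(C)Cl
Why: Imidazole-mediated silylation of a secondary alcohol is standard and leaves the existing C–O stereocentre (the future C5) untouched.

**Step 6**
Reactants: 9 (1R)-1-Ar-but-3-en-1-ol; 11 (S)-(but-3-en-2-yloxy)(tert-butyl)dimethylsilane
Product: 12 (1R,3E,5S)-5-[(tert-butyldimethylsilyl)oxy]-1-Ar-hex-3-en-1-ol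
Conditions: Hoveyda–Grubbs II (5–10 mol%), 11 (4 equiv), CH2Cl2, 40 °C
Reagents that add atoms: none
Why: Olefin cross-metathesis between a fast-reacting terminal homoallylic alkene and an excess of the slowly homodimerising branched allylic silyl ether should give the hetero-coupled product, with the E geometry favoured thermodynamically and by the allylic branching, and with C1 and C5 unaffected.

**Step 7**
Reactants: 12 (1R,3E,5S)-5-[(tert-butyldimethylsilyl)oxy]-1-Ar-hex-3-en-1-ol
Product: 13 tert-butyl (1R,3E,5S)-5-[(tert-butyldimethylsilyl)oxy]-1-Ar-hex-3-en-1-yl carbonate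
Conditions: Boc2O, DMAP, MeCN, rt
Reagents that add atoms: di-tert-butyl dicarbonate, CC(C)(C)OC(=O)OC(=O)OC(C)(C)C
Why: DMAP-catalysed acyl transfer from Boc2O converts the secondary alcohol into its tert-butyl carbonate without touching the silyl ether or the alkene.

**Step 8**
Reactants: 13 tert-butyl (1R,3E,5S)-5-[(tert-butyldimethylsilyl)oxy]-1-Ar-hex-3-en-1-yl carbonate
Product: 14 (4S,6R)-4-[(1S,2S)-2-[(tert-butyldimethylsilyl)oxy]-1-iodopropyl]-6-Ar-1,3-dioxan-2-one
Conditions: IBr (1.0 M in CH2Cl2, 1.5 equiv), PhMe, −85 °C; aq. Na2S2O3/NaHCO3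
Reagents that add atoms: iodine monobromide, IBr
Why: IBr converts the C3=C4 alkene into an iodonium ion that the Boc carbonyl oxygen opens at C3 from the opposite face, and the resulting tert-butoxy dioxanylium ion loses its tert-butyl group to bromide. The closest known reaction is the low-temperature IBr variant of the iodocarbonate cyclisation of homoallylic tert-butyl carbonates, applied here to a 1,2-disubstituted E-alkene. The 1,3-dioxan-2-one closes in the 6-exo mode via a chair-like transition state that keeps both the C1 oxazolyl substituent and the C3 side chain pseudo-equatorial, so the C1 stereocentre sets C3 syn to it (4,6-cis ring). C4 follows from the trans delivery of oxygen and iodine to the E double bond, which ties its configuration to that of C3. The step needs attack at C3 instead of C4 (6-exo over 7-endo), secured by ring size and by the electron-withdrawing C5 silyloxy group that disfavours positive charge at C4, and it needs the alkene to react before the oxazoles, secured by the low temperature and a small excess of IBr. C5 carries a TBS ether because it survives the conditions and cannot act as a competing carbonyl nucleophile.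

**Step 9**
Reactants: 14 (4S,6R)-4-[(1S,2S)-2-[(tert-butyldimethylsilyl)oxy]-1-iodopropyl]-6-Ar-1,3-dioxan-2-one
Product: 16 (1R)-1-Ar-2-[(2S,3R)-3-[(1S)-1-[(tert-butyldimethylsilyl)oxy]ethyl]oxiran-2-yl]ethan-1-ol, via iodo diol 15 (not isolated)
Conditions: K2CO3, MeOH, 0 °C → rt
Reagents that add atoms: none
Why: Methoxide cleaves the cyclic carbonate and the liberated C3 alkoxide, antiperiplanar to the C4–I bond, closes the oxirane by intramolecular Williamson displacement with inversion at C4, leaving O1 as the only free hydroxyl.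

**Step 10**
Reactants: 16 (1R)-1-Ar-2-[(2S,3R)-3-[(1S)-1-[(tert-butyldimethylsilyl)oxy]ethyl]oxiran-2-yl]ethan-1-ol; 17 13-methyltetradecanoic acid
Product: 18 (1R)-1-Ar-2-[(2S,3R)-3-[(1S)-1-[(tert-butyldimethylsilyl)oxy]ethyl]oxiran-2-yl]ethyl 13-methyltetradecanoate
Conditions: DIC, DMAP, CH2Cl2, rt
Reagents that add atoms: none
Why: Steglich esterification acylates the single free hydroxyl at O1 under neutral conditions that spare the epoxide and silyl ether, and since no bond to C1 is broken its configuration is retained.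

**Step 11**
Reactants: 18 (1R)-1-Ar-2-[(2S,3R)-3-[(1S)-1-[(tert-butyldimethylsilyl)oxy]ethyl]oxiran-2-yl]ethyl 13-methyltetradecanoate
Product: 19 (1R)-1-Ar-2-[(2S,3S)-3-[(1S)-1-hydroxyethyl]oxiran-2-yl]ethyl 13-methyltetradecanoate
Conditions: HF·pyridine, pyridine, THF, 0 °C → rt
Reagents that add atoms: none
Why: Buffered fluoride-mediated desilylation removes the secondary TBS ether under mildly acidic conditions that avoid Payne rearrangement of the resulting epoxy alcohol and leave the ester alone.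

**Step 12**
Reactants: 19 (1R)-1-Ar-2-[(2S,3S)-3-[(1S)-1-hydroxyethyl]oxiran-2-yl]ethyl 13-methyltetradecanoate
Product: 20 (1R)-1-Ar-2-[(2S,3S)-3-[(1S)-1-[(phenylcarbamoyl)oxy]ethyl]oxiran-2-yl]ethyl 13-methyltetradecanoate
Conditions: PhNCO, pyridine, CH2Cl2, rt
Reagents that add atoms: phenyl isocyanate, O=C=Nc1ccccc1
Why: Addition of the free C5 hydroxyl to phenyl isocyanate is a clean carbamoylation and installs the internal oxygen nucleophile needed for the next step.

**Step 13**
Reactants: 20 (1R)-1-Ar-2-[(2S,3S)-3-[(1S)-1-[(phenylcarbamoyl)oxy]ethyl]oxiran-2-yl]ethyl 13-methyltetradecanoate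
Product: 22 (1R,3S)-3-hydroxy-3-[(4S,5S)-5-methyl-2-oxo-1,3-dioxolan-4-yl]-1-Ar-propyl 13-methyltetradecanoate, via cyclic N-phenyl iminocarbonate 21 (not isolated)
Conditions: BF3·OEt2 (excess), Et2O/CH2Cl2, −20 °C; then 1 N H2SO4, rt
Reagents that add atoms: water, O
Why: In this carbamate-directed (urethane neighbouring-group) epoxide opening the Lewis acid activates the oxirane and the carbamate carbonyl oxygen attacks the proximal carbon C4 in 5-exo fashion with inversion while the C3–O bond is kept, and dilute acid then hydrolyses the cyclic iminocarbonate to the trans carbonate.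

**Step 14**
Reactants: 22 (1R,3S)-3-hydroxy-3-[(4S,5S)-5-methyl-2-oxo-1,3-dioxolan-4-yl]-1-Ar-propyl 13-methyltetradecanoate
Product: 23 (1R,3S,4R,5S)-3,4,5-trihydroxy-1-Ar-hexyl 13-methyltetradecanoate
Conditions: LiOH (2.2 equiv), THF/H2O, 0 °C, short contact; pH 7 buffer
Reagents that add atoms: none
Why: Chemoselective hydrolysis relies on the strained five-membered cyclic carbonate being attacked by hydroxide much faster than the hindered secondary fatty ester, and the resulting monoalkyl carbonate decarboxylates to release the 4,5-diol without touching any stereocentre.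

**Compound list**

1 | 1,3-oxazol-5-ylmethanol | OCc1cnco1 | starting material
2 | 5-(chloromethyl)-1,3-oxazole | ClCc1cnco1 | intermediate
3 | ethyl 2-chloro-1,3-oxazole-4-carboxylate | CCOC(=O)c1coc(Cl)n1 | starting material
4 | (1,3-oxazol-5-ylmethyl)zinc chloride | Cl[Zn]Cc1cnco1 | intermediate (not isolated)
5 | ethyl 2-(1,3-oxazol-5-ylmethyl)-1,3-oxazole-4-carboxylate | CCOC(=O)c1coc(Cc2cnco2)n1 | intermediate
6 | diisobutylaluminium hemiacetal of 5, [ethoxy(Ar)methoxy]diisobutylaluminium | CCOC(O[Al](CC(C)C)CC(C)C)c1coc(Cc2cnco2)n1 | intermediate (not isolated)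
7 | 2-(1,3-oxazol-5-ylmethyl)-1,3-oxazole-4-carbaldehyde | O=Cc1coc(Cc2cnco2)n1 | intermediate
8 | (1R)-1-[2-(1,3-oxazol-5-ylmethyl)-1,3-oxazol-4-yl]but-3-en-1-yl diisopinocampheylborinate (Ipc groups from (−)-α-pinene) | C=CC[C@@H](OB([C@H]3C[C@H]4C[C@@H]([C@@H]3C)C4(C)C)[C@H]3C[C@H]4C[C@@H]([C@@H]3C)C4(C)C)c1coc(Cc2cnco2)n1 | intermediate (not isolated)
9 | (1R)-1-[2-(1,3-oxazol-5-ylmethyl)-1,3-oxazol-4-yl]but-3-en-1-ol | O[C@H](CC=C)c1coc(Cc2cnco2)n1 | intermediate
10 | (S)-but-3-en-2-ol | C=C[C@H](C)O | starting material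
11 | (S)-(but-3-en-2-yloxy)(tert-butyl)dimethylsilane | C=C[C@H](C)O[Si](C)(C)C(C)(C)C | intermediate
12 | (1R,3E,5S)-5-[(tert-butyldimethylsilyl)oxy]-1-[2-(1,3-oxazol-5-ylmethyl)-1,3-oxazol-4-yl]hex-3-en-1-ol | O[C@H](C/C=C/[C@H](C)O[Si](C)(C)C(C)(C)C)c1coc(Cc2cnco2)n1 | intermediate
13 | tert-butyl (1R,3E,5S)-5-[(tert-butyldimethylsilyl)oxy]-1-[2-(1,3-oxazol-5-ylmethyl)-1,3-oxazol-4-yl]hex-3-en-1-yl carbonate | CC(C)(C)OC(=O)O[C@H](C/C=C/[C@H](C)O[Si](C)(C)C(C)(C)C)c1coc(Cc2cnco2)n1 | intermediate (key-step precursor)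
14 | (4S,6R)-4-[(1S,2S)-2-[(tert-butyldimethylsilyl)oxy]-1-iodopropyl]-6-[2-(1,3-oxazol-5-ylmethyl)-1,3-oxazol-4-yl]-1,3-dioxan-2-one (4,6-cis) | O=C1O[C@@H](c2coc(Cc3cnco3)n2)C[C@H](O1)[C@H](I)[C@H](C)O[Si](C)(C)C(C)(C)C | intermediate (key-step product)
15 | (1R,3S,4S,5S)-5-[(tert-butyldimethylsilyl)oxy]-4-iodo-1-[2-(1,3-oxazol-5-ylmethyl)-1,3-oxazol-4-yl]hexane-1,3-diol | O[C@H](C[C@H](O)[C@H](I)[C@H](C)O[Si](C)(C)C(C)(C)C)c1coc(Cc2cnco2)n1 | intermediate (not isolated)
16 | (1R)-2-[(2S,3R)-3-[(1S)-1-[(tert-butyldimethylsilyl)oxy]ethyl]oxiran-2-yl]-1-[2-(1,3-oxazol-5-ylmethyl)-1,3-oxazol-4-yl]ethan-1-ol (trans-epoxide) | O[C@H](C[C@@H]1O[C@H]1[C@H](C)O[Si](C)(C)C(C)(C)C)c1coc(Cc2cnco2)n1 | intermediate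
17 | 13-methyltetradecanoic acid | CC(C)CCCCCCCCCCCC(=O)O | starting material
18 | (1R)-2-[(2S,3R)-3-[(1S)-1-[(tert-butyldimethylsilyl)oxy]ethyl]oxiran-2-yl]-1-[2-(1,3-oxazol-5-ylmethyl)-1,3-oxazol-4-yl]ethyl 13-methyltetradecanoate | CC(C)CCCCCCCCCCCC(=O)O[C@H](C[C@@H]1O[C@H]1[C@H](C)O[Si](C)(C)C(C)(C)C)c1coc(Cc2cnco2)n1 | intermediate
19 | (1R)-2-[(2S,3S)-3-[(1S)-1-hydroxyethyl]oxiran-2-yl]-1-[2-(1,3-oxazol-5-ylmethyl)-1,3-oxazol-4-yl]ethyl 13-methyltetradecanoate | CC(C)CCCCCCCCCCCC(=O)O[C@H](C[C@@H]1O[C@H]1[C@H](C)O)c1coc(Cc2cnco2)n1 | intermediate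
20 | (1R)-1-[2-(1,3-oxazol-5-ylmethyl)-1,3-oxazol-4-yl]-2-[(2S,3S)-3-[(1S)-1-[(phenylcarbamoyl)oxy]ethyl]oxiran-2-yl]ethyl 13-methyltetradecanoate | CC(C)CCCCCCCCCCCC(=O)O[C@H](C[C@@H]1O[C@H]1[C@H](C)OC(=O)Nc1ccccc1)c1coc(Cc2cnco2)n1 | intermediate
21 | (1R,3S)-3-hydroxy-3-[(4S,5S)-5-methyl-2-(phenylimino)-1,3-dioxolan-4-yl]-1-[2-(1,3-oxazol-5-ylmethyl)-1,3-oxazol-4-yl]propyl 13-methyltetradecanoate | CC(C)CCCCCCCCCCCC(=O)O[C@H](C[C@H](O)[C@@H]1OC(=Nc2ccccc2)O[C@H]1C)c1coc(Cc2cnco2)n1 | intermediate (not isolated)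
22 | (1R,3S)-3-hydroxy-3-[(4S,5S)-5-methyl-2-oxo-1,3-dioxolan-4-yl]-1-[2-(1,3-oxazol-5-ylmethyl)-1,3-oxazol-4-yl]propyl 13-methyltetradecanoate (trans-carbonate) | CC(C)CCCCCCCCCCCC(=O)O[C@H](C[C@H](O)[C@@H]1OC(=O)O[C@H]1C)c1coc(Cc2cnco2)n1 | intermediate
23 | (1R,3S,4R,5S)-3,4,5-trihydroxy-1-[2-(1,3-oxazol-5-ylmethyl)-1,3-oxazol-4-yl]hexyl 13-methyltetradecanoate | CC(C)CCCCCCCCCCCC(=O)O[C@H](C[C@H](O)[C@H](O)[C@H](C)O)c1coc(Cc2cnco2)n1 | target

Total step count: 14. Longest linear sequence: 13 steps (steps 1–4 and 6–14, from 1 to 23); step 5 is a one-step side branch.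

**Steps most likely to fail**

Step 8. The iodonium ion may be opened with poor regiocontrol or facial control (7-endo attack at C4, or a mismatched influence of the C5 stereocentre), or the reagent may be consumed by halogenation of an oxazole. The fallback sets out from alcohol 12 and bypasses 13–16. Steglich esterification of 12 with acid 17 (DIC, DMAP, CH2Cl2) should give (1R,3E,5S)-5-[(tert-butyldimethylsilyl)oxy]-1-Ar-hex-3-en-1-yl 13-methyltetradecanoate F1. A reagent-controlled Shi epoxidation (enantiomer of the fructose-derived ketone, Oxone, K2CO3, MeCN–dimethoxymethane–aqueous buffer, 0 °C) should then convert the E-alkene into the (3S,4R)-trans-epoxide, which comes back to the route at 18.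

Step 13. The Lewis acid may be tied up by the two oxazole nitrogens, or the C1 ester carbonyl may compete as an internal nucleophile at C3, so that the opening stalls or is misdirected. The fallback sets out from epoxy alcohol 19 and uses a base-mediated carboxylative opening (Cs2CO3, CO2 at 1 atm, DMF, 40 °C). The C5 alkoxide takes up CO2 and the resulting carbonate anion should open the oxirane at C4 with inversion, giving hydroxy carbonate 22 directly, where it comes back to the route; no new compound is made (F0).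

Step 14. Under base the acyl group may migrate from O1 to the free O3 hydroxyl, or the ester may be cleaved along with the carbonate. The fallback sets out from 22. Silylation of O3 (TESOTf, 2,6-lutidine, CH2Cl2, −78 °C) should give (1R,3S)-3-[(4R,5S)-5-methyl-2-oxo-1,3-dioxolan-4-yl]-1-Ar-3-[(triethylsilyl)oxy]propyl 13-methyltetradecanoate F2. Methanolysis of the carbonate (K2CO3, MeOH, 0 °C) should then give (1R,3S,4R,5S)-4,5-dihydroxy-1-Ar-3-[(triethylsilyl)oxy]hexyl 13-methyltetradecanoate F3, which has no free O3 hydroxyl for the acyl group to migrate to. HF·pyridine in THF removes the silyl group under acidic conditions and comes back to the route at target 23.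

**Further compounds**

F1 | step 8 | (1R,3E,5S)-5-[(tert-butyldimethylsilyl)oxy]-1-[2-(1,3-oxazol-5-ylmethyl)-1,3-oxazol-4-yl]hex-3-en-1-yl 13-methyltetradecanoate | CC(C)CCCCCCCCCCCC(=O)O[C@H](C/C=C/[C@H](C)O[Si](C)(C)C(C)(C)C)c1coc(Cc2cnco2)n1
F0 | step 13 | none | none
F2 | step 14 | (1R,3S)-3-[(4R,5S)-5-methyl-2-oxo-1,3-dioxolan-4-yl]-1-[2-(1,3-oxazol-5-ylmethyl)-1,3-oxazol-4-yl]-3-[(triethylsilyl)oxy]propyl 13-methyltetradecanoate | CC(C)CCCCCCCCCCCC(=O)O[C@H](C[C@H](O[Si](CC)(CC)CC)[C@@H]1OC(=O)O[C@H]1C)c1coc(Cc2cnco2)n1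
F3 | step 14 | (1R,3S,4R,5S)-4,5-dihydroxy-1-[2-(1,3-oxazol-5-ylmethyl)-1,3-oxazol-4-yl]-3-[(triethylsilyl)oxy]hexyl 13-methyltetradecanoate | CC(C)CCCCCCCCCCCC(=O)O[C@H](C[C@H](O[Si](CC)(CC)CC)[C@H](O)[C@H](C)O)c1coc(Cc2cnco2)n1
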